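Ring positions of the chromane are numbered O1, C2, C3, C4, C4a, C5–C8, C8a throughout; the target is compound 19.

## Analysis of the target

Compound 19 is an (E)-chalcone. Its ketone aryl group is a 2,4-dihydroxyphenyl ring (ring A); its β-aryl group is C6 of an 8-hydroxy-2,2-dimethylchromane, a benzo ring (ring B) fused to a pyran (ring C: O1, C2, C3, C4, C4a, C8a). The only stereocentres are C3 and C4 of ring C, both S, with cis hydroxyl groups; C4 is benzylic and C3 lies next to the quaternary C2 with its two methyl groups. Sensitive groups are the enone, the 2'-hydroxyl of ring A (it can close onto the enone to a flavanone under base or hot acid), three oxidisable phenols, and the C4 carbinol, which is benzylic and ortho to O1 and can ionise in strong acid with loss of configuration. The hard part is the cis-diol as one enantiomer: the obvious precursor, a 2,2-dimethylchromene, is a cis-disubstituted cyclic styrene that is epoxidised well (leading to trans-diols) but dihydroxylated with poor enantiocontrol. In addition ring B needs oxygen at C8 beside O1, and the chalcone has to arrive late and be unmasked mildly. The strategy rests on ring C being the chain C2–C3–C4 spanning the ortho positions C8a and C4a, with O1 inserted between C8a and C2. Removing O1 joins C2 to C8a and leaves an indan-1-one whose cis-diol is that of an indene, whose carbonyl carbon becomes C2, and whose ortho oxygen (the later C8–OH) sits where it helps the aryl carbon to migrate.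

## Retrosynthetic reasoning

Protecting groups. Target 19 is taken back to acetonide 18 and then to tris-silyl ether 17. All three phenols are masked as one kind of silyl ether so that fluoride frees them together, and the last step is then only a mild ketal hydrolysis that breaks no bond to C3 or C4.

C6–Cβ bond. Chalcone 17 is cut between C6 of ring B and the enone β-carbon, giving aryl iodide 13 and aryl vinyl ketone 16. A Heck coupling runs under near-neutral conditions that the silyl ethers and the acetonide tolerate, and gives the (E)-alkene directly. Ketone 16 comes from acetophenone 14 through its bis-silyl ether 15; the 2'-oxygen must stay blocked, because a free 2'-hydroxyaryl vinyl ketone would cyclise.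

C6–I bond. Iodide 13 comes from chromane 12 by electrophilic iodination. C6 is para to O1, the strongest donor on ring B, so the halogen does not have to be carried through the earlier steps.

The two C2–methyl bonds. Chromane 12 is taken back to lactone 10, via lactol 11. C2 of 10 is a carbonyl carbon, so both methyl groups are added there one after the other and C2 never becomes a stereocentre.

Protecting-group exchange. Acetonide lactone 10 is derived from carbonate lactone 8 through open ester 9. The acetonide is needed for the organometallic steps that follow; the carbonate is needed for the two steps before, so the change is made here, on a lactone that methanolysis opens faster than base can deprotonate C3.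

Key disconnection, O1–C8a and O1–C2. Lactone 8 is taken back to indanone 7 by removing O1. The forward step must insert oxygen between the carbonyl carbon and the aryl carbon, not between the carbonyl carbon and C2 of the indanone. Two features of 7 are chosen for this: the ortho silyloxy group makes the aryl carbon electron-rich, and the C2 oxygen is an acyl-type (carbonate) oxygen that makes C2 a poor migrating group.

Carbonyl group. Ketone 7 comes from indane 6 by oxidation of its only CH2. The other benzylic C–H of 6 carries the carbonate oxygen and is deactivated, which is the second reason for carrying the diol as a carbonate here.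

C–O bonds and stereocentres. Carbonate 6 comes from epoxide 5 by a stereoretentive carboxylative ring expansion, and 5 from indene 4 by catalyst-controlled epoxidation. On the five-membered ring only a cis-fused carbonate can form, so the cis relation follows from the ring size and the absolute configuration from the epoxidation catalyst.

Indene. Indene 4 comes from silyl ether 2 by reduction (indanol 3) and dehydration, and 2 from commercial hydroxyindanone 1. The hydroxyl of 1 lies next to the CH2 that later becomes the carbonyl of 7, so the oxygen ends up ortho to the migrating carbon, and later at C8.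

## Alternatives that were turned down

Alternative 1: The C4–O bond is formed last, on a chromane that already has the C3 oxygen. In the forward step a high-potential quinone takes hydride from C4 of (S)-6-bromo-8-(methoxymethoxy)-2,2-dimethylchroman-3-yl tert-butyl carbonate A1. The carbonate carbonyl oxygen captures the benzylic cation on the face of the C3 oxygen, isobutene is lost, and the cis-fused cyclic carbonate A2 results.
- For: C3 can be set by established chemistry on an open-chain precursor, the tether enforces the cis relation, and the C6 bromide and C8 oxygen are present from the start. The plan would be several steps shorter than the chosen one, so on step economy it is the stronger plan.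
- Against: the C4 cation is stabilised only by O1, sits on a brominated ring and lies next to the acyloxy-bearing C3. Loss of the C3 proton to a 2H-chromene enol carbonate, the usual outcome of quinone oxidation of chromanes, competes with capture.
- Comparison: the key step would be an unprecedented reaction on a deactivated substrate. The chosen ring expansion is a known reaction type whose one open question, the migratory preference, is decided by how the substrate is built.

Alternative 2: Ring C is assembled from two fragments across C3–C4 and O1–C2. A confined chiral Brønsted acid ionises 4-bromo-2-[bis(allyloxy)methyl]-6-(methoxymethoxy)phenol A3 to the O-allyl ortho-quinone methide A4. A4 adds to the alkenylboronate A5 to give the cis-4-allyloxy-3-boryl chromane A6, in which boron stands for the C3 hydroxyl and the allyl ether for the C4 hydroxyl.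
- For: it is the most convergent plan. The ring and both stereocentres form in one step from achiral materials, and it avoids the protecting-group exchange of the chosen route. On these points it is stronger.
- Against: A5 is a trisubstituted alkene made less nucleophilic by boron. Face selectivity and the endo/exo geometry that decides cis against trans would rest entirely on a catalyst with no close model for this pair. A4 can be re-trapped by the allyl alcohol it releases. C–B oxidation beside a benzylic allyl ether and a deallylation still follow.
- Comparison: the chosen route sets both centres by an epoxidation with long precedent on indenes and then only carries them along.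

Alternative 3: The O1–C8a bond is formed by adding the C2 alkoxide to an aryne. A hindered lithium amide turns the chloroarene 2-[(4S,5S)-5-(2-chlorophenyl)-2,2-dimethyl-1,3-dioxolan-4-yl]propan-2-ol A7 into its alkoxide and, by deprotonation ortho to chlorine, into the C8–C8a aryne. The alkoxide adds at C8a and the C8 aryllithium is borylated to give A8.
- For: the gem-dimethyl carbinol is made by simple double methyl addition before ring closure, so the lactone-to-gem-dimethyl conversion of the chosen route is not needed, and no migratory-aptitude question arises. On both points it is stronger.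
- Against: the cis-dioxolane of A7 is an erythro diol, which asymmetric dihydroxylation of the easily made (E)-alkene does not give. The benzylic acetonide C–H of A7 is acidic towards the amide base and its anion would expel the neighbouring oxygen. A tertiary alkoxide must outrun the amide in adding to the aryne. C8–B must still be oxidised and C6 functionalised.
- Comparison: the length is similar, but control rests on a tandem anionic sequence under the most basic conditions of any plan. The chosen route uses mild, individually known steps and brings the C8 oxygen in with the starting material.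

Key step: step 6

Remarks on the chemistry: the enantiomeric excess from step 3 is assumed to be raised to single-enantiomer level by recrystallisation of 6 or 7, and all later steps conserve it. Lactol 11 is drawn as the cyclic hemiketal (both C2 epimers), in equilibrium with its open hydroxy ketone form.

## Route

Step 1
Reactants: 1 4-hydroxyindan-1-one
Product: 2 4-(triisopropylsilyloxy)indan-1-one
Conditions: i-Pr3SiCl, imidazole, DMF, rt
Reagents that add atoms: triisopropylsilyl chloride, CC(C)[Si](Cl)(C(C)C)C(C)C
Why: Standard phenol silylation; the bulky aryl silyl ether survives hydride, acid, hypochlorite, peroxide, peracid and organometallic steps and later keeps C7 of the chromane from competing in the iodination.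

Step 2
Reactants: 2 4-(triisopropylsilyloxy)indan-1-one
Product: 4 7-(triisopropylsilyloxy)-1H-indene, via racemic indanol 3 (not isolated)
Conditions: NaBH4, MeOH/THF, 0 °C; then TsOH·H2O (cat.), toluene, 80 °C
Reagents that add atoms: none
Why: NaBH4 reduction of the aryl ketone, then acid-catalysed dehydration of the benzylic alcohol; the double bond can only form towards C2, so the remaining CH2 is the one beside the silyloxy-bearing ring carbon, and no stereocentre survives.

Step 3
Reactants: 4 7-(triisopropylsilyloxy)-1H-indene
Product: 5 (1S,2R)-1,2-epoxy-4-(triisopropylsilyloxy)indane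
Conditions: (S,S)-Mn(salen)Cl [salen = N,N'-bis(3,5-di-tert-butylsalicylidene)cyclohexane-1,2-diamine dianion] (3 mol %), 4-phenylpyridine N-oxide, aq. NaOCl (pH 11.3), CH2Cl2, 0 °C
Reagents that add atoms: sodium hypochlorite, [Na+].[O-]Cl
Why: Jacobsen epoxidation of a cis-disubstituted cyclic styrene; with indenes the (S,S)-catalyst gives the (1S,2R)-epoxide, and the remote silyloxy group should not change the facial preference. Both stereocentres of the route are set here.

Step 4
Reactants: 5 (1S,2R)-1,2-epoxy-4-(triisopropylsilyloxy)indane
Product: 6 (1S,2R)-4-(triisopropylsilyloxy)indane-1,2-diyl carbonate (cis-fused cyclic carbonate)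
Conditions: CO2 (10 bar), n-Bu4NBr (10 mol %), MeCN, 80 °C
Reagents that add atoms: carbon dioxide, O=C=O
Why: Halide-catalysed cycloaddition of CO2 to an epoxide: bromide opens the benzylic C1–O bond with inversion, the C2 alkoxide is carboxylated and the carbonate oxygen displaces bromide with a second inversion, so C1 is retained and C2 is never touched. A five-membered carbonate on the indane can only be cis-fused.

Step 5
Reactants: 6 (1S,2R)-4-(triisopropylsilyloxy)indane-1,2-diyl carbonate
Product: 7 (2S,3S)-cis-2,3-(carbonyldioxy)-7-(triisopropylsilyloxy)indan-1-one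
Conditions: t-BuOOH (70% aq.), Rh2(cap)4 (cap = caprolactamate, 1 mol %), NaHCO3, ClCH2CH2Cl, 40 °C
Reagents that add atoms: tert-butyl hydroperoxide, CC(C)(C)OO
Why: Catalytic benzylic C–H oxidation by peroxyl-radical hydrogen abstraction. The only other benzylic C–H (C1–H) carries a carbonate oxygen and is deactivated towards the electrophilic radical as benzylic esters are (1-acyloxyindanes are oxidised at the remote CH2), so the methylene should react. The cis ring fusion keeps the new α-stereocentre from epimerising, since its epimer would be a trans-fused bicycle.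

Step 6
Reactants: 7 (2S,3S)-cis-2,3-(carbonyldioxy)-7-(triisopropylsilyloxy)indan-1-one
Product: 8 (3S,4S)-cis-3,4-(carbonyldioxy)-8-(triisopropylsilyloxy)chroman-2-one
Conditions: CF3CO3H [from (CF3CO)2O and urea·H2O2], Na2HPO4, CH2Cl2, 0 °C to rt
Reagents that add atoms: trifluoroperacetic acid, OOC(=O)C(F)(F)F
Why: Baeyer–Villiger oxidation: the peracid adds to the ketone to give the Criegee adduct, and the group antiperiplanar to the O–O bond shifts from carbon to oxygen as trifluoroacetate leaves. The closest known reaction type is the ring expansion of electron-rich indan-1-ones to 3,4-dihydrocoumarins by aryl migration. Migration of aryl carbon C7a creates the O–aryl bond (O1–C8a), the O–C(=O) bond (O1–C2) comes from the adduct, and the five-membered ketone becomes the six-membered lactone; this is a ring expansion by 1,2-shift, not a cyclisation, so no exo or endo mode applies. No stereocentre is formed: C2 and C3 of 7 are spectators and become C3 and C4 of 8 with the cis relation unchanged. The selectivity needed is aryl migration over C2 migration. The ortho silyloxy group stabilises the phenonium-like transition state of the aryl shift, while the C2 oxygen is a carbonate oxygen whose lone pair is engaged with the carbonyl and which withdraws inductively, so C2 migrates poorly; an ether-type oxygen at C2 would compete more strongly. The Na2HPO4 buffer protects the carbonate and the silyl ether, and once the ring carries the acyloxy group it is too electron-poor for ring oxidation.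

Step 7
Reactants: 8 (3S,4S)-cis-3,4-(carbonyldioxy)-8-(triisopropylsilyloxy)chroman-2-one
Product: 10 (3S,4S)-cis-3,4-(isopropylidenedioxy)-8-(triisopropylsilyloxy)chroman-2-one, via methyl ester triol 9 (not isolated)
Conditions: K2CO3 (0.5 equiv), MeOH, −10 to 0 °C, AcOH quench; then Me2C(OMe)2, camphorsulfonic acid (cat.), toluene, 5 Å sieves, rt to 70 °C
Reagents that add atoms: 2,2-dimethoxypropane, COC(C)(C)OC
Why: Base-catalysed transesterification opens the aryl lactone and the cyclic carbonate at low temperature; methanolysis of an aryl ester is much faster than deprotonation at C3, so β-elimination should not compete. Acid-catalysed ketalisation of the cis-diol and lactonisation of the phenol with the cis-disposed ester, driven by removal of methanol, then give the acetonide lactone. No bond to C3 or C4 is broken.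

Step 8
Reactants: 10 (3S,4S)-cis-3,4-(isopropylidenedioxy)-8-(triisopropylsilyloxy)chroman-2-one
Product: 12 (3S,4S)-3,4-(isopropylidenedioxy)-2,2-dimethyl-8-(triisopropylsilyloxy)chromane, via cyclic hemiketal 11 (not isolated)
Conditions: MeLi (1.1 equiv), THF, −78 °C, aq. NH4Cl; then Me3Al (5 equiv), CH2Cl2, −78 to 0 °C
Reagents that add atoms: methyllithium, [Li]C; trimethylaluminium, C[Al](C)C
Why: One equivalent of MeLi adds to the aryl lactone at −78 °C, and the cis-fused dioxolane holds the adduct as the cyclic hemiketal. Excess Me3Al ionises the aluminium hemiketalate to the cyclic oxocarbenium ion and transfers methyl (Lewis-acid-mediated C-alkylation of a lactol, as in C-glycoside synthesis). C2 ends with two identical methyl groups, so no stereocentre is created.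

Step 9
Reactants: 12 (3S,4S)-3,4-(isopropylidenedioxy)-2,2-dimethyl-8-(triisopropylsilyloxy)chromane
Product: 13 (3S,4S)-6-iodo-3,4-(isopropylidenedioxy)-2,2-dimethyl-8-(triisopropylsilyloxy)chromane
Conditions: N-iodosuccinimide, CF3CO2H (10 mol %), MeCN, 0 °C
Reagents that add atoms: N-iodosuccinimide, O=C1CCC(=O)N1I
Why: Electrophilic aromatic iodination: the alkyl ether oxygen O1 is the strongest donor and directs para to C6, as silylated guaiacols are halogenated para to the alkoxy group. C5 is shielded by the C4 substituent and C7 by the silyl group.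

Step 10
Reactants: 14 2',4'-dihydroxyacetophenone
Product: 15 2',4'-bis(triisopropylsilyloxy)acetophenone
Conditions: i-Pr3SiOTf (2.4 equiv), 2,6-lutidine, CH2Cl2, 0 °C to rt
Reagents that add atoms: triisopropylsilyl trifluoromethanesulfonate, CC(C)[Si](OS(=O)(=O)C(F)(F)F)(C(C)C)C(C)C
Why: Silylation of both phenols; the triflate also reaches the hydrogen-bonded 2'-hydroxyl, and 2,6-lutidine is too weak a base to form the silyl enol ether. The 2'-oxygen must be blocked because a free 2'-hydroxyaryl vinyl ketone would cyclise to a chromanone.

Step 11
Reactants: 15 2',4'-bis(triisopropylsilyloxy)acetophenone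
Product: 16 1-[2,4-bis(triisopropylsilyloxy)phenyl]prop-2-en-1-one
Conditions: (CH2O)n, i-Pr2NH2+ CF3CO2− (1 equiv), CF3CO2H (10 mol %), THF, reflux
Reagents that add atoms: paraformaldehyde (as formaldehyde), C=O
Why: α-Methylenation of a methyl ketone by Mannich condensation with formaldehyde and in-situ elimination of the amine. The aryl vinyl ketone is prone to polymerise and is used at once.

Step 12
Reactants: 13 (3S,4S)-6-iodo-3,4-(isopropylidenedioxy)-2,2-dimethyl-8-(triisopropylsilyloxy)chromane; 16 1-[2,4-bis(triisopropylsilyloxy)phenyl]prop-2-en-1-one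
Product: 17 (E)-1-[2,4-bis(triisopropylsilyloxy)phenyl]-3-[(3S,4S)-3,4-(isopropylidenedioxy)-2,2-dimethyl-8-(triisopropylsilyloxy)chroman-6-yl]prop-2-en-1-one
Conditions: Pd(OAc)2 (5 mol %), n-Bu4NCl, NaHCO3, DMF, 60 °C
Reagents that add atoms: none
Why: Mizoroki–Heck reaction under ligand-free conditions with a tetraalkylammonium chloride: oxidative addition of the aryl iodide to zerovalent palladium, syn insertion of the enone with the aryl group at the terminal carbon, and syn β-hydride elimination to the (E)-enone. The mild base and temperature spare the silyl ethers and the acetonide.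

Step 13
Reactants: 17 (E)-1-[2,4-bis(triisopropylsilyloxy)phenyl]-3-[(3S,4S)-3,4-(isopropylidenedioxy)-2,2-dimethyl-8-(triisopropylsilyloxy)chroman-6-yl]prop-2-en-1-one
Product: 18 (E)-1-(2,4-dihydroxyphenyl)-3-[(3S,4S)-8-hydroxy-3,4-(isopropylidenedioxy)-2,2-dimethylchroman-6-yl]prop-2-en-1-one
Conditions: n-Bu4NF (3.3 equiv), AcOH (3.3 equiv), THF, 0 °C
Reagents that add atoms: none
Why: Fluoride cleavage of the three aryl silyl ethers. Acetic acid buffers the phenoxides so that the 2'-phenoxide does not add to the enone, and the acetonide is untouched.

Step 14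
Reactants: 18 (E)-1-(2,4-dihydroxyphenyl)-3-[(3S,4S)-8-hydroxy-3,4-(isopropylidenedioxy)-2,2-dimethylchroman-6-yl]prop-2-en-1-one
Product: 19 (E)-1-(2,4-dihydroxyphenyl)-3-[(3S,4S)-3,4,8-trihydroxy-2,2-dimethylchroman-6-yl]prop-2-en-1-one (target)
Conditions: AcOH/H2O (4:1), 40 °C
Reagents that add atoms: none
Why: Mild acid hydrolysis of the acetonide by cleavage at the ketal carbon, which breaks neither the C3–O nor the C4–O bond, so the cis-diol is released with retention. The conditions should be too mild to ionise C4 or to close the 2'-hydroxychalcone to the flavanone.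

## Compound list

1 | 4-hydroxyindan-1-one | O=C1CCc2c(O)cccc21 | starting material
2 | 4-(triisopropylsilyloxy)indan-1-one | O=C1CCc2c(O[Si](C(C)C)(C(C)C)C(C)C)cccc21 | intermediate
3 | racemic 4-(triisopropylsilyloxy)indan-1-ol | OC1CCc2c(O[Si](C(C)C)(C(C)C)C(C)C)cccc21 | intermediate
4 | 7-(triisopropylsilyloxy)-1H-indene | C1=Cc2cccc(O[Si](C(C)C)(C(C)C)C(C)C)c2C1 | intermediate
5 | (1S,2R)-1,2-epoxy-4-(triisopropylsilyloxy)indane | C1c2c(O[Si](C(C)C)(C(C)C)C(C)C)cccc2[C@@H]3O[C@H]13 | intermediate
6 | (1S,2R)-4-(triisopropylsilyloxy)indane-1,2-diyl carbonate | C1c2c(O[Si](C(C)C)(C(C)C)C(C)C)cccc2[C@H](OC3=O)[C@@H]1O3 | intermediate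
7 | (2S,3S)-cis-2,3-(carbonyldioxy)-7-(triisopropylsilyloxy)indan-1-one | O=C1c2c(O[Si](C(C)C)(C(C)C)C(C)C)cccc2[C@H](OC3=O)[C@@H]1O3 | intermediate
8 | (3S,4S)-cis-3,4-(carbonyldioxy)-8-(triisopropylsilyloxy)chroman-2-one | O=C1Oc2c(O[Si](C(C)C)(C(C)C)C(C)C)cccc2[C@H](OC3=O)[C@@H]1O3 | intermediate
9 | methyl (2S,3S)-2,3-dihydroxy-3-[2-hydroxy-3-(triisopropylsilyloxy)phenyl]propanoate | COC(=O)[C@@H](O)[C@@H](O)c1cccc(O[Si](C(C)C)(C(C)C)C(C)C)c1O | intermediate
10 | (3S,4S)-cis-3,4-(isopropylidenedioxy)-8-(triisopropylsilyloxy)chroman-2-one | O=C1Oc2c(O[Si](C(C)C)(C(C)C)C(C)C)cccc2[C@H](OC3(C)C)[C@@H]1O3 | intermediate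
11 | (3S,4S)-2-hydroxy-3,4-(isopropylidenedioxy)-2-methyl-8-(triisopropylsilyloxy)chromane, both C2 epimers | CC1(O)Oc2c(O[Si](C(C)C)(C(C)C)C(C)C)cccc2[C@H](OC3(C)C)[C@@H]1O3 | intermediate
12 | (3S,4S)-3,4-(isopropylidenedioxy)-2,2-dimethyl-8-(triisopropylsilyloxy)chromane | CC1(C)Oc2c(O[Si](C(C)C)(C(C)C)C(C)C)cccc2[C@H](OC3(C)C)[C@@H]1O3 | intermediate
13 | (3S,4S)-6-iodo-3,4-(isopropylidenedioxy)-2,2-dimethyl-8-(triisopropylsilyloxy)chromane | CC1(C)Oc2c(O[Si](C(C)C)(C(C)C)C(C)C)cc(I)cc2[C@H](OC3(C)C)[C@@H]1O3 | intermediate
14 | 2',4'-dihydroxyacetophenone | CC(=O)c1ccc(O)cc1O | starting material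
15 | 2',4'-bis(triisopropylsilyloxy)acetophenone | CC(=O)c1ccc(O[Si](C(C)C)(C(C)C)C(C)C)cc1O[Si](C(C)C)(C(C)C)C(C)C | intermediate
16 | 1-[2,4-bis(triisopropylsilyloxy)phenyl]prop-2-en-1-one | C=CC(=O)c1ccc(O[Si](C(C)C)(C(C)C)C(C)C)cc1O[Si](C(C)C)(C(C)C)C(C)C | intermediate
17 | (E)-1-[2,4-bis(triisopropylsilyloxy)phenyl]-3-[(3S,4S)-3,4-(isopropylidenedioxy)-2,2-dimethyl-8-(triisopropylsilyloxy)chroman-6-yl]prop-2-en-1-one | CC1(C)Oc2c(O[Si](C(C)C)(C(C)C)C(C)C)cc(/C=C/C(=O)c4ccc(O[Si](C(C)C)(C(C)C)C(C)C)cc4O[Si](C(C)C)(C(C)C)C(C)C)cc2[C@H](OC3(C)C)[C@@H]1O3 | intermediate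
18 | (E)-1-(2,4-dihydroxyphenyl)-3-[(3S,4S)-8-hydroxy-3,4-(isopropylidenedioxy)-2,2-dimethylchroman-6-yl]prop-2-en-1-one | CC1(C)Oc2c(O)cc(/C=C/C(=O)c4ccc(O)cc4O)cc2[C@H](OC3(C)C)[C@@H]1O3 | intermediate
19 | (E)-1-(2,4-dihydroxyphenyl)-3-[(3S,4S)-3,4,8-trihydroxy-2,2-dimethylchroman-6-yl]prop-2-en-1-one | CC1(C)Oc2c(O)cc(/C=C/C(=O)c3ccc(O)cc3O)cc2[C@H](O)[C@@H]1O | target

## Step count and least certain steps

Total: 14 steps. Longest linear sequence: 12 steps (steps 1–9 and 12–14); steps 10 and 11 form the side branch.

Step 6 (key step). The most likely failure is slow formation of the Criegee adduct at a carbonyl flanked by the bulky silyloxy group, so that electrophilic oxidation of the silyloxy-arene, or a residual shift of C2, competes with the aryl shift. The fallback sets out from 7. Buffered desilylation (HF·pyridine, THF, 0 °C) gives (2S,3S)-cis-2,3-(carbonyldioxy)-7-hydroxyindan-1-one F1. Its ortho-hydroxyl hydrogen-bonds to the carbonyl and makes the aryl group the migrating group in a Dakin-type oxidation (H2O2, B(OH)3, THF), the classical behaviour of ortho-hydroxyaryl ketones. This gives (3S,4S)-cis-3,4-(carbonyldioxy)-8-hydroxychroman-2-one F2, and silylation (i-Pr3SiOTf, 2,6-lutidine) returns to 8.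

Step 5. Hydrogen abstraction at the crowded methylene beside the silyloxy group may be slow, so that on forcing, abstraction at the carbonate-bearing C1–H or oxidation of the arene takes over. The fallback sets out from 6 and separates C–H cleavage from oxidation. Radical bromination (N-bromosuccinimide, AIBN, PhCF3, 80 °C; the bromine atom is small and avoids the acyloxy-bearing C–H) gives the 3-bromo derivative of 6 as both C3 epimers, F3. Silver-assisted hydrolysis (AgNO3, aqueous acetone) gives the corresponding benzylic alcohol F4, and Dess–Martin oxidation returns to 7.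

Step 7. Base may trigger β-elimination across C3–C4 of 8 towards a 3-oxygenated coumarin, or the silyl group may migrate between the two catechol oxygens once the phenoxide is free. The fallback avoids base on the lactone by putting the acetonide in early; it sets out from 5. Acetone with catalytic BF3·OEt2 at −30 °C (benzylic opening and closure, only the cis-fused ketal possible) gives (1S,2R)-cis-1,2-(isopropylidenedioxy)-4-(triisopropylsilyloxy)indane F5. Benzylic oxidation as in step 5 gives (2S,3S)-cis-2,3-(isopropylidenedioxy)-7-(triisopropylsilyloxy)indan-1-one F6, and Baeyer–Villiger oxidation as in step 6 returns to 10. This line gives up the deactivation of C1–H and of C2 by the carbonate and relies on the ortho silyloxy aryl group alone.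

Step 8. The tetrahedral adduct may collapse to the open keto-phenoxide and take up a second methyl, or Me3Al may transfer methyl to the open-chain ketone instead of ionising the hemiketal. The fallback uses no carbanion addition and no oxocarbenium ion; it sets out from 10. Methylenation with Cp2TiMe2 (toluene, 70 °C) gives the exocyclic enol ether (3S,4S)-3,4-(isopropylidenedioxy)-2-methylidene-8-(triisopropylsilyloxy)chromane F7. Cyclopropanation (Et2Zn, CH2I2) gives the spiro-cyclopropane F8, and hydrogenolysis of its CH2–CH2 bond (H2, PtO2, EtOAc/AcOH) returns to 12.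

Step 12. Polymerisation or decomposition of vinyl ketone 16 may outrun the coupling with the electron-rich aryl iodide. The fallback builds the enone by aldol chemistry and sets out from 13 and 15. Iodine–lithium exchange and formylation (n-BuLi, THF, −78 °C; DMF) give the 6-carbaldehyde F9. Addition of the lithium enolate of 15 (LiN(SiMe3)2, THF, −78 °C) gives the β-hydroxy ketone F10, and dehydration (MsCl, Et3N, then DBU) returns to 17.

Step 14. Acid may ionise C4 (epimerisation) or close the free 2'-hydroxychalcone to the flavanone while the acetonide is hydrolysed. The fallback moves the acid step to a stage without the chalcone and ends with fluoride; it sets out from 13. Hydrolysis (AcOH/H2O, 40 °C) gives (3S,4S)-6-iodo-2,2-dimethyl-8-(triisopropylsilyloxy)chromane-3,4-diol F11. Heck coupling with 16 under the conditions of step 12 gives the tris-silylated chalcone diol F12, and n-Bu4NF/AcOH returns to 19.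

## Further compounds

F1 | step 6 | (2S,3S)-cis-2,3-(carbonyldioxy)-7-hydroxyindan-1-one | O=C1c2c(O)cccc2[C@H](OC3=O)[C@@H]1O3
F2 | step 6 | (3S,4S)-cis-3,4-(carbonyldioxy)-8-hydroxychroman-2-one | O=C1Oc2c(O)cccc2[C@H](OC3=O)[C@@H]1O3
F3 | step 5 | 3-bromo derivative of 6, cis-carbonate (1S,2S centres), both C3 epimers | BrC1c2c(O[Si](C(C)C)(C(C)C)C(C)C)cccc2[C@H](OC3=O)[C@@H]1O3
F4 | step 5 | 3-hydroxy derivative of 6, cis-carbonate, both C3 epimers | OC1c2c(O[Si](C(C)C)(C(C)C)C(C)C)cccc2[C@H](OC3=O)[C@@H]1O3
F5 | step 7 | (1S,2R)-cis-1,2-(isopropylidenedioxy)-4-(triisopropylsilyloxy)indane | C1c2c(O[Si](C(C)C)(C(C)C)C(C)C)cccc2[C@H](OC3(C)C)[C@@H]1O3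
F6 | step 7 | (2S,3S)-cis-2,3-(isopropylidenedioxy)-7-(triisopropylsilyloxy)indan-1-one | O=C1c2c(O[Si](C(C)C)(C(C)C)C(C)C)cccc2[C@H](OC3(C)C)[C@@H]1O3
F7 | step 8 | (3S,4S)-3,4-(isopropylidenedioxy)-2-methylidene-8-(triisopropylsilyloxy)chromane | C=C1Oc2c(O[Si](C(C)C)(C(C)C)C(C)C)cccc2[C@H](OC3(C)C)[C@@H]1O3
F8 | step 8 | (3S,4S)-3,4-(isopropylidenedioxy)-8-(triisopropylsilyloxy)spiro[chromane-2,1'-cyclopropane] | C1CC12Oc3c(O[Si](C(C)C)(C(C)C)C(C)C)cccc3[C@H](OC4(C)C)[C@@H]2O4
F9 | step 12 | (3S,4S)-3,4-(isopropylidenedioxy)-2,2-dimethyl-8-(triisopropylsilyloxy)chromane-6-carbaldehyde | CC1(C)Oc2c(O[Si](C(C)C)(C(C)C)C(C)C)cc(C=O)cc2[C@H](OC3(C)C)[C@@H]1O3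
F10 | step 12 | 1-[2,4-bis(triisopropylsilyloxy)phenyl]-3-hydroxy-3-[(3S,4S)-3,4-(isopropylidenedioxy)-2,2-dimethyl-8-(triisopropylsilyloxy)chroman-6-yl]propan-1-one, both carbinol epimers | CC1(C)Oc2c(O[Si](C(C)C)(C(C)C)C(C)C)cc(C(O)CC(=O)c4ccc(O[Si](C(C)C)(C(C)C)C(C)C)cc4O[Si](C(C)C)(C(C)C)C(C)C)cc2[C@H](OC3(C)C)[C@@H]1O3
F11 | step 14 | (3S,4S)-6-iodo-2,2-dimethyl-8-(triisopropylsilyloxy)chromane-3,4-diol | CC1(C)Oc2c(O[Si](C(C)C)(C(C)C)C(C)C)cc(I)cc2[C@H](O)[C@@H]1O
F12 | step 14 | (E)-1-[2,4-bis(triisopropylsilyloxy)phenyl]-3-[(3S,4S)-3,4-dihydroxy-2,2-dimethyl-8-(triisopropylsilyloxy)chroman-6-yl]prop-2-en-1-one | CC1(C)Oc2c(O[Si](C(C)C)(C(C)C)C(C)C)cc(/C=C/C(=O)c3ccc(O[Si](C(C)C)(C(C)C)C(C)C)cc3O[Si](C(C)C)(C(C)C)C(C)C)cc2[C@H](O)[C@@H]1O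
A1 | alternative 1 | (S)-6-bromo-8-(methoxymethoxy)-2,2-dimethylchroman-3-yl tert-butyl carbonate | CC1(C)Oc2c(OCOC)cc(Br)cc2C[C@@H]1OC(=O)OC(C)(C)C
A2 | alternative 1 | (3S,4S)-cis-6-bromo-8-(methoxymethoxy)-2,2-dimethylchromane-3,4-diyl carbonate | CC1(C)Oc2c(OCOC)cc(Br)cc2[C@H](OC3=O)[C@@H]1O3
A3 | alternative 2 | 4-bromo-2-[bis(allyloxy)methyl]-6-(methoxymethoxy)phenol | C=CCOC(OCC=C)c1cc(Br)cc(OCOC)c1O
A4 | alternative 2 | 6-[(allyloxy)methylidene]-4-bromo-2-(methoxymethoxy)cyclohexa-2,4-dien-1-one | C=CCOC=C1C=C(Br)C=C(OCOC)C1=O
A5 | alternative 2 | 4,4,5,5-tetramethyl-2-(2-methylprop-1-en-1-yl)-1,3,2-dioxaborolane | CC(C)=CB1OC(C)(C)C(C)(C)O1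
A6 | alternative 2 | (3S,4R)-cis-4-allyloxy-6-bromo-8-(methoxymethoxy)-2,2-dimethyl-3-(pinacolatoboryl)chromane | CC1(C)Oc2c(OCOC)cc(Br)cc2[C@H](OCC=C)[C@@H]1B3OC(C)(C)C(C)(C)O3
A7 | alternative 3 | 2-[(4S,5S)-5-(2-chlorophenyl)-2,2-dimethyl-1,3-dioxolan-4-yl]propan-2-ol | CC(C)(O)[C@H]1OC(C)(C)O[C@H]1c1ccccc1Cl
A8 | alternative 3 | (3S,4S)-cis-3,4-(isopropylidenedioxy)-2,2-dimethyl-8-(pinacolatoboryl)chromane | CC1(C)Oc2c(B3OC(C)(C)C(C)(C)O3)cccc2[C@H](OC3(C)C)[C@@H]1O3
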